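(All runs are calculated for substances that don't exist.)

Follow the substrate left, not the product made.

| flask | substrate | coupling partner | remark | time |
|---|---|---|---|---|
| delta | 0.13 M | 0.20 M | run made earlier |  |
| epsilon | 0.40 M | 0.20 M | run made earlier |  |
| maple | 0.20 M | 0.200 M |  | 15 h |
| ash | 0.20 M | 0.240 M |  | 15 h |
| larch | 0.20 M | 0.800 M |  | 15 h |

| run | time / h | double product / % | first product / % |
|---|---|---|---|
| delta | 0.833 | 26.8 | 0.7 |
| delta | 2.00 | 35.0 | 0 |
| delta | 2.50 | 35.8 | 0 |
| delta | 4.00 | 37.4 | 0 |
| delta | 5.00 | 38.2 | 0 |
| epsilon | 0.417 | 3.9 | 1.6 |
| epsilon | 0.667 | 3.7 | 0 |
| epsilon | 1.00 | 4.3 | 0 |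
| epsilon | 2.00 | 5.0 | 0.1 |
| epsilon | 3.00 | 4.5 | 0.1 |
| epsilon | 5.00 | 3.7 | 0 |

(each reading ± 0.5 percentage points)

- what was read earlier has a scatter of 0.5 percentage points, one standard deviation
- steps under discussion: coupling partner + other mono adduct -> double product + by-product; substrate + coupling partner -> first product + by-product; substrate + coupling partner -> other mono adduct + by-product; first product + by-product -> side product; coupling partner + first product -> double product + by-product

* final double product, as a percentage of the substrate charged, for each flask in turn (maple, ash, larch)

Does the coupling partner last? Each substrate consumed takes one partner, whichever mono adduct forms, and each double product takes one more. Take the last delta reading, 38.2%, as the double product that a fully consumed charge gives. That yields 138% as the partner demand, the partner needed per substrate charged to consume the whole charge. Delta itself had 1.54 per substrate, more than this.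

Maple has 1.00 and ash 1.20, both below the demand, so the coupling partner should be the limiting reagent in those two flasks. Larch has 4.00, above it, so in larch the substrate should be the limiting reagent.

How much do maple and ash give? Once the partner is used up, the balance says that double product equals the fraction of substrate left plus the partner charged beyond the substrate. In maple that excess is nil, and in ash it is 20.0% of the substrate charged. If the delta share held for the substrate consumed, my own figures would be 27.5% for maple and 33.2% for ash. Other mono adduct still standing at the end lowers both.

The forecast is 17%, 26% and 42%, below my figures for maple and ash, and it says of those two: “Partner balance, substrate loss plus double product, then gives about 17% at 1.0 equivalent and 26% at 1.2 equivalents.”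

    coupling partner + other mono adduct → double product + by-product (k = 0.510 L mol⁻¹ min⁻¹)
    substrate + coupling partner → first product + by-product (k = 0.420 L mol⁻¹ min⁻¹)
    substrate + coupling partner → other mono adduct + by-product (k = 0.240 L mol⁻¹ min⁻¹)
    first product + by-product → side product (k = 2.10 L mol⁻¹ min⁻¹)
    coupling partner + first product → double product + by-product (k = 0.0600 L mol⁻¹ min⁻¹)

The flasks give 17.7%, 26.7% and 43.2%. In ash, 0% of the coupling partner is left at 15.0 h, and the double product stands 20 percentage points above the 6.69% of substrate left, beside 9.09% of other mono adduct. Applied to larch, the partner demand says that 65.4% of its coupling partner should remain, and 64% is left at 15.0 h.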